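**Assumption:** the target has no stereocentre (it is achiral), so no enantiocontrol is needed; the only stereo-element in the route is the E-alkene of the chalcone, which is destroyed on ring closure.

## Retrosynthetic overview

1. Target ⇐ hydrogenolysis of four benzyl ethers; 3-OMe ⇐ O-methylation of a flavonol; 3-OH ⇐ epoxidation/rearrangement of the flavone C2=C3 bond.
2. Ring C (the only ring formed, after the fragment union) ⇐ oxidative cyclisation of a 2'-hydroxychalcone.
3. Chalcone ⇐ intermolecular crossed aldol (Claisen–Schmidt) condensation of a ring A acetophenone with a ring B benzaldehyde; this C–C bond becomes C2–C3 of the flavone.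
4. Ring A ketone ⇐ 2,4,6-trihydroxyacetophenone by 4,6-di-O-benzylation, 3,5-dibromination and copper-mediated double methoxylation.
5. Ring B aldehyde ⇐ 3,4-bis(benzyloxy)benzaldehyde by Baeyer–Villiger oxidation to the phenol, O-methylation and Vilsmeier formylation.

## Route

**Step 1**
Reactants: 1 2,4,6-trihydroxyacetophenone
Product: 2 1-[2,4-bis(benzyloxy)-6-hydroxyphenyl]ethanone
Conditions: BnBr (2.1 equiv), K2CO3 (2.2 equiv), DMF, rt
Reagents that add atoms: benzyl bromide, BrCc1ccccc1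
Why: Williamson etherification in which the 4-OH and one of the two equivalent ortho-OH groups react, while the last ortho-OH is held in a hydrogen bond to the acetyl carbonyl and stays free at two equivalents of BnBr.

**Step 2**
Reactants: 2 1-[2,4-bis(benzyloxy)-6-hydroxyphenyl]ethanone
Product: 3 1-[2,4-bis(benzyloxy)-3,5-dibromo-6-hydroxyphenyl]ethanone
Conditions: NBS (2.05 equiv), MeCN, 0 °C → rt
Reagents that add atoms: N-bromosuccinimide, O=C1CCC(=O)N1Br
Why: Electrophilic aromatic bromination at the only two free ring positions, each ortho/para to three oxygen donors, which is much faster than bromination of the acetyl methyl group.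

**Step 3**
Reactants: 3 1-[2,4-bis(benzyloxy)-3,5-dibromo-6-hydroxyphenyl]ethanone
Product: 4 1-[2,4-bis(benzyloxy)-6-hydroxy-3,5-dimethoxyphenyl]ethanone
Conditions: NaOMe (25% in MeOH, 8 equiv), CuBr (0.5 equiv), DMF, 100 °C, N2; then 1 M HCl
Reagents that add atoms: sodium methoxide, [Na+].[O-]C
Why: Ullmann-type copper-mediated aryl ether synthesis, which replaces both aryl bromides by methoxide, tolerates an ortho-phenoxide and a ring carbonyl (as in the bromovanillin-to-syringaldehyde conversion) and leaves benzyl ethers untouched.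

**Step 4**
Reactants: 5 3,4-bis(benzyloxy)benzaldehyde
Product: 7 3,4-bis(benzyloxy)phenol, via aryl formate 6 (not isolated)
Conditions: mCPBA (1.3 equiv), CH2Cl2, 0 °C → rt; aq. NaHCO3 wash; then K2CO3 (cat.), MeOH, rt
Reagents that add atoms: 3-chloroperoxybenzoic acid (mCPBA), OOC(=O)c1cccc(Cl)c1
Why: Baeyer–Villiger (Dakin-type) oxidation in which the electron-rich aryl group migrates to give the aryl formate, which methanol then transesterifies to the phenol.

**Step 5**
Reactants: 7 3,4-bis(benzyloxy)phenol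
Product: 8 1,2-bis(benzyloxy)-4-methoxybenzene
Conditions: MeI (1.5 equiv), K2CO3, acetone, reflux
Reagents that add atoms: iodomethane, CI
Why: Williamson O-methylation of the only free phenol.

**Step 6**
Reactants: 8 1,2-bis(benzyloxy)-4-methoxybenzene
Product: 10 4,5-bis(benzyloxy)-2-methoxybenzaldehyde, via aryl iminium chloride 9 (not isolated)
Conditions: POCl3 (1.5 equiv), DMF, 0 → 70 °C; then ice-water, 50 °C
Reagents that add atoms: N,N-dimethylformamide, CN(C)C=O; water, O
Why: Vilsmeier–Haack formylation at the unhindered position ortho to OMe and para to a benzyloxy group (the same selectivity as 1,2,4-trimethoxybenzene to 2,4,5-trimethoxybenzaldehyde), followed by hydrolysis of the iminium salt.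

**Step 7**
Reactants: 4 1-[2,4-bis(benzyloxy)-6-hydroxy-3,5-dimethoxyphenyl]ethanone; 10 4,5-bis(benzyloxy)-2-methoxybenzaldehyde
Product: 12 (E)-1-[2,4-bis(benzyloxy)-6-hydroxy-3,5-dimethoxyphenyl]-3-[4,5-bis(benzyloxy)-2-methoxyphenyl]prop-2-en-1-one, via racemic aldol adduct 11 (not isolated)
Conditions: KOH (50% aq., 10 equiv), EtOH–THF, rt, 48 h; then 1 M HCl
Reagents that add atoms: none
Why: Claisen–Schmidt crossed aldol condensation in which only the methyl ketone can enolise and the aldehyde cannot, and E1cB dehydration of the aldol gives the conjugated E-enone as the thermodynamic alkene.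

**Step 8**
Reactants: 12 (E)-1-[2,4-bis(benzyloxy)-6-hydroxy-3,5-dimethoxyphenyl]-3-[4,5-bis(benzyloxy)-2-methoxyphenyl]prop-2-en-1-one
Product: 14 5,7-bis(benzyloxy)-2-[4,5-bis(benzyloxy)-2-methoxyphenyl]-6,8-dimethoxy-4H-chromen-4-one, via racemic flavanone 13 (not isolated)
Conditions: I2 (10 mol%), DMSO, 125 °C, 2–3 h; then aq. Na2S2O3 wash
Reagents that add atoms: none
Why: Iodine/DMSO oxidative cyclisation, in which oxa-Michael closure gives the flavanone, α-iodination and loss of HI give the flavone, and DMSO reoxidises HI to I2; the flavanone stereocentre is lost.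

**Step 9**
Reactants: 14 5,7-bis(benzyloxy)-2-[4,5-bis(benzyloxy)-2-methoxyphenyl]-6,8-dimethoxy-4H-chromen-4-one
Product: 16 5,7-bis(benzyloxy)-2-[4,5-bis(benzyloxy)-2-methoxyphenyl]-3-hydroxy-6,8-dimethoxy-4H-chromen-4-one, via racemic 2,3-epoxide 15 (not isolated)
Conditions: dimethyldioxirane (ca. 0.08 M in acetone, 4 equiv), CH2Cl2, 0 °C → rt; then p-TsOH·H2O (cat.), CH2Cl2, rt
Reagents that add atoms: dimethyldioxirane, CC1(C)OO1
Why: Dioxirane epoxidation of the enol-ether-like C2=C3 bond, then acid-catalysed epoxide opening at C2 and loss of H-3 to give the flavonol, so the epoxide stereocentres vanish.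

**Step 10**
Reactants: 16 5,7-bis(benzyloxy)-2-[4,5-bis(benzyloxy)-2-methoxyphenyl]-3-hydroxy-6,8-dimethoxy-4H-chromen-4-one
Product: 17 5,7-bis(benzyloxy)-2-[4,5-bis(benzyloxy)-2-methoxyphenyl]-3,6,8-trimethoxy-4H-chromen-4-one
Conditions: MeI (2 equiv), K2CO3, acetone, reflux
Reagents that add atoms: iodomethane, CI
Why: Williamson O-methylation of the 3-OH, the only free hydroxyl since every other oxygen is benzylated or methylated.

**Step 11**
Reactants: 17 5,7-bis(benzyloxy)-2-[4,5-bis(benzyloxy)-2-methoxyphenyl]-3,6,8-trimethoxy-4H-chromen-4-one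
Product: 18 5,7,4',5'-tetrahydroxy-3,6,8,2'-tetramethoxyflavone
Conditions: H2 (1 atm), 10% Pd/C, THF–MeOH, rt; filter and concentrate under N2
Reagents that add atoms: none
Why: Catalytic hydrogenolysis cleaves the four benzyl aryl ethers, while the methyl ethers and the tetrasubstituted, vinylogous-ester C2=C3 bond of the 3-methoxyflavone are inert under these mild conditions.

## Compound list

1 | 2,4,6-trihydroxyacetophenone | CC(=O)c1c(O)cc(O)cc1O | starting material
2 | 1-[2,4-bis(benzyloxy)-6-hydroxyphenyl]ethanone | CC(=O)c1c(O)cc(OCc2ccccc2)cc1OCc1ccccc1 | intermediate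
3 | 1-[2,4-bis(benzyloxy)-3,5-dibromo-6-hydroxyphenyl]ethanone | CC(=O)c1c(O)c(Br)c(OCc2ccccc2)c(Br)c1OCc1ccccc1 | intermediate
4 | 1-[2,4-bis(benzyloxy)-6-hydroxy-3,5-dimethoxyphenyl]ethanone | CC(=O)c1c(O)c(OC)c(OCc2ccccc2)c(OC)c1OCc1ccccc1 | intermediate
5 | 3,4-bis(benzyloxy)benzaldehyde | O=Cc1ccc(OCc2ccccc2)c(OCc2ccccc2)c1 | starting material
6 | 3,4-bis(benzyloxy)phenyl formate (formed in situ) | O=COc1ccc(OCc2ccccc2)c(OCc2ccccc2)c1 | intermediate
7 | 3,4-bis(benzyloxy)phenol | Oc1ccc(OCc2ccccc2)c(OCc2ccccc2)c1 | intermediate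
8 | 1,2-bis(benzyloxy)-4-methoxybenzene | COc1ccc(OCc2ccccc2)c(OCc2ccccc2)c1 | intermediate
9 | [4,5-bis(benzyloxy)-2-methoxyphenyl]methylidene(dimethyl)iminium chloride (formed in situ) | COc1cc(OCc2ccccc2)c(OCc2ccccc2)cc1C=[N+](C)C.[Cl-] | intermediate
10 | 4,5-bis(benzyloxy)-2-methoxybenzaldehyde | COc1cc(OCc2ccccc2)c(OCc2ccccc2)cc1C=O | intermediate
11 | 1-[2,4-bis(benzyloxy)-6-hydroxy-3,5-dimethoxyphenyl]-3-[4,5-bis(benzyloxy)-2-methoxyphenyl]-3-hydroxypropan-1-one (racemic, formed in situ) | COc1cc(OCc2ccccc2)c(OCc2ccccc2)cc1C(O)CC(=O)c1c(O)c(OC)c(OCc2ccccc2)c(OC)c1OCc1ccccc1 | intermediate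
12 | (E)-1-[2,4-bis(benzyloxy)-6-hydroxy-3,5-dimethoxyphenyl]-3-[4,5-bis(benzyloxy)-2-methoxyphenyl]prop-2-en-1-one | COc1cc(OCc2ccccc2)c(OCc2ccccc2)cc1/C=C/C(=O)c1c(O)c(OC)c(OCc2ccccc2)c(OC)c1OCc1ccccc1 | intermediate
13 | 5,7-bis(benzyloxy)-2-[4,5-bis(benzyloxy)-2-methoxyphenyl]-6,8-dimethoxychroman-4-one (racemic, formed in situ) | COc1cc(OCc2ccccc2)c(OCc2ccccc2)cc1C1CC(=O)c2c(OCc3ccccc3)c(OC)c(OCc3ccccc3)c(OC)c2O1 | intermediate
14 | 5,7-bis(benzyloxy)-2-[4,5-bis(benzyloxy)-2-methoxyphenyl]-6,8-dimethoxy-4H-chromen-4-one | COc1cc(OCc2ccccc2)c(OCc2ccccc2)cc1-c1cc(=O)c2c(OCc3ccccc3)c(OC)c(OCc3ccccc3)c(OC)c2o1 | intermediate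
15 | 2,3-epoxide of flavone 14 (oxirane fused across C2–C3, aryl on C2; racemic, ring fusion necessarily cis; formed in situ) | COc1cc(OCc2ccccc2)c(OCc2ccccc2)cc1C12OC1C(=O)c1c(OCc3ccccc3)c(OC)c(OCc3ccccc3)c(OC)c1O2 | intermediate
16 | 5,7-bis(benzyloxy)-2-[4,5-bis(benzyloxy)-2-methoxyphenyl]-3-hydroxy-6,8-dimethoxy-4H-chromen-4-one | COc1cc(OCc2ccccc2)c(OCc2ccccc2)cc1-c1oc2c(OC)c(OCc3ccccc3)c(OC)c(OCc3ccccc3)c2c(=O)c1O | intermediate
17 | 5,7-bis(benzyloxy)-2-[4,5-bis(benzyloxy)-2-methoxyphenyl]-3,6,8-trimethoxy-4H-chromen-4-one | COc1cc(OCc2ccccc2)c(OCc2ccccc2)cc1-c1oc2c(OC)c(OCc3ccccc3)c(OC)c(OCc3ccccc3)c2c(=O)c1OC | intermediate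
18 | 5,7,4',5'-tetrahydroxy-3,6,8,2'-tetramethoxyflavone | COc1cc(O)c(O)cc1-c1oc2c(OC)c(O)c(OC)c(O)c2c(=O)c1OC | target

## Step count and risks

Total steps: 11. Longest linear sequence: 8 steps (1 → 2 → 3 → 4 → 12 → 14 → 16 → 17 → 18; the ring B branch 5 → 7 → 8 → 10 → 12 → 18 is equally long).

The three steps most likely to fail are steps 3, 8 and 9.

**Step 3 (double copper-mediated methoxylation).** The bromide flanked by two benzyloxy groups is hindered, and hydrodebromination or incomplete exchange may compete. The fallback sets out from 3 and comes back at 4. Benzylate the remaining phenol (BnBr, K2CO3, DMF) to give 1-[2,4,6-tris(benzyloxy)-3,5-dibromophenyl]ethanone F1. Exchange both bromides for hydroxyl by palladium-catalysed C–O coupling with hydroxide (Pd2(dba)3, tBuXPhos, KOH, dioxane–H2O, 100 °C) to give 1-[2,4,6-tris(benzyloxy)-3,5-dihydroxyphenyl]ethanone F2. Methylate the two new phenols (MeI, K2CO3, acetone) to give 1-[2,4,6-tris(benzyloxy)-3,5-dimethoxyphenyl]ethanone F3. Finally remove one of the two equivalent benzyl groups ortho to the carbonyl by chelation-controlled cleavage (MgBr2·OEt2, toluene–Et2O, reflux), which gives 4.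

**Step 8 (iodine/DMSO cyclisation).** The HI formed at 125 °C can cleave the 5-O-benzyl group, and the electron-rich rings may be iodinated. The fallback sets out from 12 and comes back at 16, bypassing 14. It is an Algar–Flynn–Oyamada oxidation (30% H2O2, NaOH, MeOH–THF, 0 °C → rt): oxidative cyclisation gives racemic trans-5,7-bis(benzyloxy)-2-[4,5-bis(benzyloxy)-2-methoxyphenyl]-3-hydroxy-6,8-dimethoxychroman-4-one F4, which is dehydrogenated in the same flask to flavonol 16. Competing aurone formation from the 6'-alkoxy chalcone is the known weakness of this alternative.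

**Step 9 (dioxirane oxidation of the flavone).** Epoxidation of the hindered, fully substituted chromone is slow, and long exposure to the oxidant can attack benzylic C–H bonds or the electron-rich ring B. The fallback sets out from 14 and comes back at 16. Deprotonate C3 with LiN(iPr)2 in THF at −78 °C and trap with B(OMe)3 to give dimethyl {5,7-bis(benzyloxy)-2-[4,5-bis(benzyloxy)-2-methoxyphenyl]-6,8-dimethoxy-4-oxo-4H-chromen-3-yl}boronate F5. Oxidise this without isolation (H2O2, AcOH, 0 °C → rt) to flavonol 16.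

## Further compounds

F1 | step 3 | 1-[2,4,6-tris(benzyloxy)-3,5-dibromophenyl]ethanone | CC(=O)c1c(OCc2ccccc2)c(Br)c(OCc2ccccc2)c(Br)c1OCc1ccccc1
F2 | step 3 | 1-[2,4,6-tris(benzyloxy)-3,5-dihydroxyphenyl]ethanone | CC(=O)c1c(OCc2ccccc2)c(O)c(OCc2ccccc2)c(O)c1OCc1ccccc1
F3 | step 3 | 1-[2,4,6-tris(benzyloxy)-3,5-dimethoxyphenyl]ethanone | CC(=O)c1c(OCc2ccccc2)c(OC)c(OCc2ccccc2)c(OC)c1OCc1ccccc1
F4 | step 8 | trans-5,7-bis(benzyloxy)-2-[4,5-bis(benzyloxy)-2-methoxyphenyl]-3-hydroxy-6,8-dimethoxychroman-4-one (racemic; the 2R,3R enantiomer is drawn) | COc1cc(OCc2ccccc2)c(OCc2ccccc2)cc1[C@@H]1[C@H](C(=O)c2c(OCc3ccccc3)c(OC)c(OCc3ccccc3)c(OC)c2O1)O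
F5 | step 9 | dimethyl {5,7-bis(benzyloxy)-2-[4,5-bis(benzyloxy)-2-methoxyphenyl]-6,8-dimethoxy-4-oxo-4H-chromen-3-yl}boronate | COc1cc(OCc2ccccc2)c(OCc2ccccc2)cc1-c1oc2c(OC)c(OCc3ccccc3)c(OC)c(OCc3ccccc3)c2c(=O)c1B(OC)OC
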